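The route rests on cutting the aryl ketone bond C4–C4a of the flavanone. Pyranone ring C is closed late by an intramolecular Friedel–Crafts acylation of an (S)-3-aryl-3-aryloxypropanoic acid that already carries the C2 stereocentre and the complete benzylated, biaryl-linked apigenin unit. The step exploits the local mirror symmetry of the phloroglucinol ring A: its two carbons ortho to the ether oxygen O1 are equivalent and each lies ortho/para to three oxygens, so acylation can only give the C4–C4a bond. C2 is set by asymmetric transfer hydrogenation and Mitsunobu inversion; the C5'–C6'' biaryl bond comes from a Suzuki coupling with 6-iodoapigenin tribenzyl ether; hydrogenolysis ends the route.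

Key step: step 10

Remark: the C5'–C6'' biaryl axis carries no configurational label in the target and is treated as freely rotating; rotamers of the benzylated intermediates 12–15 are of no consequence. Apigenin, 3-bromo-4,5-dihydroxybenzaldehyde and 3,5-bis(benzyloxy)phenol are taken as commercial.

Step 1
Reactants: 1 apigenin
Product: 2 7-(benzyloxy)-2-[4-(benzyloxy)phenyl]-5-hydroxy-4H-chromen-4-one
Conditions: BnBr (2.2 equiv), K2CO3, DMF, rt
Reagents that add atoms: benzyl bromide, BrCc1ccccc1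
Why: Williamson etherification in which the 5-OH, hydrogen-bonded to the C4 carbonyl, should stay free while the unchelated 7- and 4'-phenols are benzylated.

Step 2
Reactants: 2 7-(benzyloxy)-2-[4-(benzyloxy)phenyl]-5-hydroxy-4H-chromen-4-one
Product: 3 7-(benzyloxy)-2-[4-(benzyloxy)phenyl]-5-hydroxy-6-iodo-4H-chromen-4-one
Conditions: BnMe3N+ ICl2− (1.1 equiv), CaCO3, CH2Cl2/MeOH, rt
Reagents that add atoms: benzyltrimethylammonium dichloroiodate, C[N+](C)(C)Cc1ccccc1.Cl[I-]Cl
Why: Electrophilic aromatic iodination which, with O7 alkylated and the 5-OH free, should be directed ortho to the free phenol, to C6 and not C8.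

Step 3
Reactants: 3 7-(benzyloxy)-2-[4-(benzyloxy)phenyl]-5-hydroxy-6-iodo-4H-chromen-4-one
Product: 4 5,7-bis(benzyloxy)-2-[4-(benzyloxy)phenyl]-6-iodo-4H-chromen-4-one
Conditions: BnBr, K2CO3, n-Bu4NI (cat.), DMF, 60 °C
Reagents that add atoms: benzyl bromide, BrCc1ccccc1
Why: Williamson etherification in which heat and iodide catalysis should overcome chelation and the flanking iodine, so that the coupling partner carries no free phenol.

Step 4
Reactants: 5 3-bromo-4,5-dihydroxybenzaldehyde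
Product: 6 3,4-bis(benzyloxy)-5-bromobenzaldehyde
Conditions: BnBr (2.3 equiv), K2CO3, DMF, 50 °C
Reagents that add atoms: benzyl bromide, BrCc1ccccc1
Why: Double Williamson etherification of the catechol; aldehyde and aryl bromide are inert.

Step 5
Reactants: 6 3,4-bis(benzyloxy)-5-bromobenzaldehyde
Product: 7 ethyl 3-[3,4-bis(benzyloxy)-5-bromophenyl]-3-oxopropanoate
Conditions: N2CHCO2Et, NbCl5 (5 mol %), CH2Cl2, rt
Reagents that add atoms: ethyl diazoacetate, CCOC(=O)C=[N+]=[N-]
Why: Roskamp homologation, in which the diazo carbon adds to the Lewis-acid-activated aldehyde and a 1,2-hydride shift with loss of N2 gives the β-keto ester directly.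

Step 6
Reactants: 7 ethyl 3-[3,4-bis(benzyloxy)-5-bromophenyl]-3-oxopropanoate
Product: 8 ethyl (3R)-3-[3,4-bis(benzyloxy)-5-bromophenyl]-3-hydroxypropanoate
Conditions: RuCl[(R,R)-TsDPEN](p-cymene) (1 mol %), HCO2H/Et3N (5:2), EtOAc, 35 °C
Reagents that add atoms: none
Why: Noyori–Ikariya asymmetric transfer hydrogenation of an aryl ketone, in which the (R,R)-ligand should deliver hydride to the Si face through the CH/π-organised six-membered transition state and set the (R)-carbinol, leaving aryl bromide and benzyl ethers untouched.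

Step 7
Reactants: 8 ethyl (3R)-3-[3,4-bis(benzyloxy)-5-bromophenyl]-3-hydroxypropanoate; 9 3,5-bis(benzyloxy)phenol
Product: 10 ethyl (3S)-3-[3,4-bis(benzyloxy)-5-bromophenyl]-3-[3,5-bis(benzyloxy)phenoxy]propanoate
Conditions: PPh3, DIAD, toluene, −10 °C to rt
Reagents that add atoms: none
Why: Mitsunobu etherification in which SN2 displacement of the oxyphosphonium by the phenoxide inverts the carbinol centre from (R) to (S), while the meta-bromine and the doubly flanked, twisted 4-benzyloxy group disfavour competing ionisation.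

Step 8
Reactants: 10 ethyl (3S)-3-[3,4-bis(benzyloxy)-5-bromophenyl]-3-[3,5-bis(benzyloxy)phenoxy]propanoate; 4 5,7-bis(benzyloxy)-2-[4-(benzyloxy)phenyl]-6-iodo-4H-chromen-4-one
Product: 12 ethyl (3S)-3-{3,4-bis(benzyloxy)-5-[5,7-bis(benzyloxy)-2-(4-(benzyloxy)phenyl)-4-oxo-4H-chromen-6-yl]phenyl}-3-[3,5-bis(benzyloxy)phenoxy]propanoate, via pinacol boronate 11 (not isolated)
Conditions: B2pin2, PdCl2(dppf), KOAc, dioxane, 85 °C; then 4, Pd(OAc)2, SPhos, K3PO4, H2O, 65 °C
Reagents that add atoms: none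
Why: Miyaura borylation followed in the same flask by Suzuki–Miyaura coupling, in which the bulky electron-rich SPhos ligand should allow the tri-ortho-substituted biaryl to form and the weak bases leave the ester α-position and the stereocentre untouched.

Step 9
Reactants: 12 ethyl (3S)-3-{3,4-bis(benzyloxy)-5-[5,7-bis(benzyloxy)-2-(4-(benzyloxy)phenyl)-4-oxo-4H-chromen-6-yl]phenyl}-3-[3,5-bis(benzyloxy)phenoxy]propanoate
Product: 13 (3S)-3-{3,4-bis(benzyloxy)-5-[5,7-bis(benzyloxy)-2-(4-(benzyloxy)phenyl)-4-oxo-4H-chromen-6-yl]phenyl}-3-[3,5-bis(benzyloxy)phenoxy]propanoic acid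
Conditions: LiOH·H2O, THF/MeOH/H2O, 0 °C to rt; then aq. HCl to pH 3
Reagents that add atoms: lithium hydroxide, [Li+].[OH-]
Why: Ester saponification by acyl–oxygen cleavage, which should be faster than E1cB loss of the β-aryloxy group and gives an inert carboxylate, while the benzylated flavone withstands cold dilute hydroxide.

Step 10
Reactants: 13 (3S)-3-{3,4-bis(benzyloxy)-5-[5,7-bis(benzyloxy)-2-(4-(benzyloxy)phenyl)-4-oxo-4H-chromen-6-yl]phenyl}-3-[3,5-bis(benzyloxy)phenoxy]propanoic acid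
Product: 15 (2S)-5,7-bis(benzyloxy)-2-{3,4-bis(benzyloxy)-5-[5,7-bis(benzyloxy)-2-(4-(benzyloxy)phenyl)-4-oxo-4H-chromen-6-yl]phenyl}chroman-4-one, via mixed anhydride 14 (not isolated)
Conditions: (CF3CO)2O (1.5 equiv), CH2Cl2, 0 °C to rt
Reagents that add atoms: none
Why: Trifluoroacetic anhydride converts the acid into mixed anhydride 14, whose acyl carbon (the future C4) is attacked by the ring A carbon ortho to the ether oxygen O1 (the future C4a), and loss of a proton with expulsion of trifluoroacetate gives the aryl ketone; this is the intramolecular Friedel–Crafts cycloacylation by which 3-aryloxypropanoic acids are turned into chroman-4-ones. Ring C closes in a 6-exo-trig mode, the carbonyl being exocyclic to the six-membered ring that forms. No stereocentre is created; C2, set in steps 6 and 7, lies β to the new ketone and is neither deprotonated nor ionised under these conditions, so it should be carried through unchanged. The step needs a single regioisomer on ring A, guaranteed because the 3,5-bis(benzyloxy)phenoxy ring has a local mirror plane through O1 and its two ortho carbons are identical. It also needs attack by ring A and not by ring B (which would give an indan-1-one), secured because the ring A carbon is ortho/para to three oxygens and closes a six-membered ring, whereas C2' and C6' of ring B are far less activated. Finally, the benzylic C2–O1 bond must not ionise, which is favoured by the weakly acidic medium (only liberated CF3CO2H at 0 °C) and by the twisted, doubly flanked 4'-benzyloxy group being a poor donor.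

Step 11
Reactants: 15 (2S)-5,7-bis(benzyloxy)-2-{3,4-bis(benzyloxy)-5-[5,7-bis(benzyloxy)-2-(4-(benzyloxy)phenyl)-4-oxo-4H-chromen-6-yl]phenyl}chroman-4-one
Product: 16 (2S)-2-{3,4-dihydroxy-5-[5,7-dihydroxy-2-(4-hydroxyphenyl)-4-oxo-4H-chromen-6-yl]phenyl}-5,7-dihydroxychroman-4-one (target)
Conditions: H2 (1 atm), 10% Pd/C, THF/MeOH, rt
Reagents that add atoms: none
Why: Catalytic hydrogenolysis of the seven benzyl ethers under neutral conditions, which should neither enolise nor open the flavanone, so the (2S) centre is retained, and which cleaves benzyl ethers much faster than it reduces the flavone C2=C3 bond or the ketones.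

Compound list
1 | apigenin, 5,7-dihydroxy-2-(4-hydroxyphenyl)-4H-chromen-4-one | O=c1cc(-c2ccc(O)cc2)oc2cc(O)cc(O)c12 | starting material
2 | 7-(benzyloxy)-2-[4-(benzyloxy)phenyl]-5-hydroxy-4H-chromen-4-one | O=c1cc(-c2ccc(OCc3ccccc3)cc2)oc2cc(OCc3ccccc3)cc(O)c12 | intermediate
3 | 7-(benzyloxy)-2-[4-(benzyloxy)phenyl]-5-hydroxy-6-iodo-4H-chromen-4-one | O=c1cc(-c2ccc(OCc3ccccc3)cc2)oc2cc(OCc3ccccc3)c(I)c(O)c12 | intermediate
4 | 5,7-bis(benzyloxy)-2-[4-(benzyloxy)phenyl]-6-iodo-4H-chromen-4-one | O=c1cc(-c2ccc(OCc3ccccc3)cc2)oc2cc(OCc3ccccc3)c(I)c(OCc3ccccc3)c12 | intermediate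
5 | 3-bromo-4,5-dihydroxybenzaldehyde | O=Cc1cc(O)c(O)c(Br)c1 | starting material
6 | 3,4-bis(benzyloxy)-5-bromobenzaldehyde | O=Cc1cc(OCc2ccccc2)c(OCc2ccccc2)c(Br)c1 | intermediate
7 | ethyl 3-[3,4-bis(benzyloxy)-5-bromophenyl]-3-oxopropanoate | CCOC(=O)CC(=O)c1cc(OCc2ccccc2)c(OCc2ccccc2)c(Br)c1 | intermediate
8 | ethyl (3R)-3-[3,4-bis(benzyloxy)-5-bromophenyl]-3-hydroxypropanoate | CCOC(=O)C[C@@H](O)c1cc(OCc2ccccc2)c(OCc2ccccc2)c(Br)c1 | intermediate
9 | 3,5-bis(benzyloxy)phenol | Oc1cc(OCc2ccccc2)cc(OCc2ccccc2)c1 | starting material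
10 | ethyl (3S)-3-[3,4-bis(benzyloxy)-5-bromophenyl]-3-[3,5-bis(benzyloxy)phenoxy]propanoate | CCOC(=O)C[C@H](Oc1cc(OCc2ccccc2)cc(OCc2ccccc2)c1)c1cc(OCc2ccccc2)c(OCc2ccccc2)c(Br)c1 | intermediate
11 | ethyl (3S)-3-[3,4-bis(benzyloxy)-5-(4,4,5,5-tetramethyl-1,3,2-dioxaborolan-2-yl)phenyl]-3-[3,5-bis(benzyloxy)phenoxy]propanoate (pinacol boronate, not isolated) | CCOC(=O)C[C@H](Oc1cc(OCc2ccccc2)cc(OCc2ccccc2)c1)c1cc(OCc2ccccc2)c(OCc2ccccc2)c(B2OC(C)(C)C(C)(C)O2)c1 | intermediate
12 | ethyl (3S)-3-{3,4-bis(benzyloxy)-5-[5,7-bis(benzyloxy)-2-(4-(benzyloxy)phenyl)-4-oxo-4H-chromen-6-yl]phenyl}-3-[3,5-bis(benzyloxy)phenoxy]propanoate | CCOC(=O)C[C@H](Oc1cc(OCc2ccccc2)cc(OCc2ccccc2)c1)c1cc(OCc2ccccc2)c(OCc2ccccc2)c(-c2c(OCc3ccccc3)cc3oc(-c4ccc(OCc5ccccc5)cc4)cc(=O)c3c2OCc2ccccc2)c1 | intermediate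
13 | (3S)-3-{3,4-bis(benzyloxy)-5-[5,7-bis(benzyloxy)-2-(4-(benzyloxy)phenyl)-4-oxo-4H-chromen-6-yl]phenyl}-3-[3,5-bis(benzyloxy)phenoxy]propanoic acid | OC(=O)C[C@H](Oc1cc(OCc2ccccc2)cc(OCc2ccccc2)c1)c1cc(OCc2ccccc2)c(OCc2ccccc2)c(-c2c(OCc3ccccc3)cc3oc(-c4ccc(OCc5ccccc5)cc4)cc(=O)c3c2OCc2ccccc2)c1 | intermediate
14 | mixed anhydride of acid 13 with trifluoroacetic acid (not isolated) | O=C(OC(=O)C(F)(F)F)C[C@H](Oc1cc(OCc2ccccc2)cc(OCc2ccccc2)c1)c1cc(OCc2ccccc2)c(OCc2ccccc2)c(-c2c(OCc3ccccc3)cc3oc(-c4ccc(OCc5ccccc5)cc4)cc(=O)c3c2OCc2ccccc2)c1 | intermediate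
15 | (2S)-5,7-bis(benzyloxy)-2-{3,4-bis(benzyloxy)-5-[5,7-bis(benzyloxy)-2-(4-(benzyloxy)phenyl)-4-oxo-4H-chromen-6-yl]phenyl}chroman-4-one | O=C1C[C@@H](c2cc(OCc3ccccc3)c(OCc3ccccc3)c(-c3c(OCc4ccccc4)cc4oc(-c5ccc(OCc6ccccc6)cc5)cc(=O)c4c3OCc3ccccc3)c2)Oc2cc(OCc3ccccc3)cc(OCc3ccccc3)c21 | intermediate
16 | (2S)-2-{3,4-dihydroxy-5-[5,7-dihydroxy-2-(4-hydroxyphenyl)-4-oxo-4H-chromen-6-yl]phenyl}-5,7-dihydroxychroman-4-one | O=C1C[C@@H](c2cc(O)c(O)c(-c3c(O)cc4oc(-c5ccc(O)cc5)cc(=O)c4c3O)c2)Oc2cc(O)cc(O)c21 | target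

Total step count: 11. Longest linear sequence: 8 steps (steps 4 to 11, from compound 5); the iodoflavone branch (steps 1 to 3) joins at step 8.

Steps most likely to fail

1. Step 10 (key step). The acidic acylating medium may ionise the benzylic C–O bond of 13 or 14, expelling the phloroglucinol ether, forming the cinnamic acid and eroding the configuration. Alternatively, ring A may be C-trifluoroacetylated before it cyclises. The fallback closes ring C at O1–C2 instead and sets out from 6 and 4. Aldehyde 6 is borylated and coupled with 4 under the conditions of step 8, through 3,4-bis(benzyloxy)-5-(4,4,5,5-tetramethyl-1,3,2-dioxaborolan-2-yl)benzaldehyde F1 (not isolated), to give 3,4-bis(benzyloxy)-5-[5,7-bis(benzyloxy)-2-(4-(benzyloxy)phenyl)-4-oxo-4H-chromen-6-yl]benzaldehyde F2. Claisen–Schmidt condensation of F2 with commercial 1-[2-hydroxy-4,6-bis(benzyloxy)phenyl]ethanone (KOH, EtOH/THF, rt) should give the (E)-2'-hydroxychalcone F3. Intramolecular oxa-Michael addition of the 2'-phenol under the appropriate pseudoenantiomer of a quinine- or quinidine-derived bifunctional thiourea (toluene, rt) should then set C2 as (S) and return to the route at 15. If the selectivity is insufficient, cyclisation with NaOAc in EtOH and separation on a chiral stationary phase remains.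

2. Step 7 (Mitsunobu). The betaine may dehydrate the β-hydroxy ester to the cinnamate instead of promoting substitution, and partial ionisation at the benzylic carbon may cost stereochemical fidelity. The fallback removes the acidifying ester during the substitution and sets out from 8. Reduction with LiBH4 (THF, 0 °C to rt) gives (1R)-1-[3,4-bis(benzyloxy)-5-bromophenyl]propane-1,3-diol F4. Selective silylation of the primary alcohol (TBSCl, imidazole, CH2Cl2) gives (1R)-1-[3,4-bis(benzyloxy)-5-bromophenyl]-3-(tert-butyldimethylsilyloxy)propan-1-ol F5. Mitsunobu reaction with 9 (PPh3, DIAD, toluene), now with no acidic α-hydrogens, should give with inversion the (S)-aryl ether F6. TBAF (THF) frees the primary alcohol F7, and TEMPO/PhI(OAc)2 (MeCN/H2O) oxidises it to (3S)-3-[3,4-bis(benzyloxy)-5-bromophenyl]-3-[3,5-bis(benzyloxy)phenoxy]propanoic acid F8. Esterification (EtI, K2CO3, DMF) returns to the route at 10.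

3. Step 8 (one-pot borylation and Suzuki coupling). The ortho-alkoxy boronate may protodeboronate before the slow transmetalation onto the hindered arylpalladium iodide, or the aqueous base may trigger β-elimination of the aryloxy group from the ester. The fallback is a base-free Stille coupling and sets out from 10. Stannylation (Me3SnSnMe3, Pd(PPh3)4, toluene, 100 °C) gives ethyl (3S)-3-[3,4-bis(benzyloxy)-5-(trimethylstannyl)phenyl]-3-[3,5-bis(benzyloxy)phenoxy]propanoate F9. Coupling of F9 with 4 (Pd(PPh3)4, CuI, CsF, DMF, 50 °C) should return to the route at 12.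

Further compounds
F1 | step 10 | 3,4-bis(benzyloxy)-5-(4,4,5,5-tetramethyl-1,3,2-dioxaborolan-2-yl)benzaldehyde | O=Cc1cc(OCc2ccccc2)c(OCc2ccccc2)c(B2OC(C)(C)C(C)(C)O2)c1
F2 | step 10 | 3,4-bis(benzyloxy)-5-[5,7-bis(benzyloxy)-2-(4-(benzyloxy)phenyl)-4-oxo-4H-chromen-6-yl]benzaldehyde | O=Cc1cc(OCc2ccccc2)c(OCc2ccccc2)c(-c2c(OCc3ccccc3)cc3oc(-c4ccc(OCc5ccccc5)cc4)cc(=O)c3c2OCc2ccccc2)c1
F3 | step 10 | (E)-1-[2-hydroxy-4,6-bis(benzyloxy)phenyl]-3-{3,4-bis(benzyloxy)-5-[5,7-bis(benzyloxy)-2-(4-(benzyloxy)phenyl)-4-oxo-4H-chromen-6-yl]phenyl}prop-2-en-1-one | O=C(/C=C/c1cc(OCc2ccccc2)c(OCc2ccccc2)c(-c2c(OCc3ccccc3)cc3oc(-c4ccc(OCc5ccccc5)cc4)cc(=O)c3c2OCc2ccccc2)c1)c1c(O)cc(OCc2ccccc2)cc1OCc1ccccc1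
F4 | step 7 | (1R)-1-[3,4-bis(benzyloxy)-5-bromophenyl]propane-1,3-diol | OCC[C@@H](O)c1cc(OCc2ccccc2)c(OCc2ccccc2)c(Br)c1
F5 | step 7 | (1R)-1-[3,4-bis(benzyloxy)-5-bromophenyl]-3-(tert-butyldimethylsilyloxy)propan-1-ol | CC(C)(C)[Si](C)(C)OCC[C@@H](O)c1cc(OCc2ccccc2)c(OCc2ccccc2)c(Br)c1
F6 | step 7 | tert-butyl{(3S)-3-[3,4-bis(benzyloxy)-5-bromophenyl]-3-[3,5-bis(benzyloxy)phenoxy]propoxy}dimethylsilane | CC(C)(C)[Si](C)(C)OCC[C@H](Oc1cc(OCc2ccccc2)cc(OCc2ccccc2)c1)c1cc(OCc2ccccc2)c(OCc2ccccc2)c(Br)c1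
F7 | step 7 | (3S)-3-[3,4-bis(benzyloxy)-5-bromophenyl]-3-[3,5-bis(benzyloxy)phenoxy]propan-1-ol | OCC[C@H](Oc1cc(OCc2ccccc2)cc(OCc2ccccc2)c1)c1cc(OCc2ccccc2)c(OCc2ccccc2)c(Br)c1
F8 | step 7 | (3S)-3-[3,4-bis(benzyloxy)-5-bromophenyl]-3-[3,5-bis(benzyloxy)phenoxy]propanoic acid | OC(=O)C[C@H](Oc1cc(OCc2ccccc2)cc(OCc2ccccc2)c1)c1cc(OCc2ccccc2)c(OCc2ccccc2)c(Br)c1
F9 | step 8 | ethyl (3S)-3-[3,4-bis(benzyloxy)-5-(trimethylstannyl)phenyl]-3-[3,5-bis(benzyloxy)phenoxy]propanoate | CCOC(=O)C[C@H](Oc1cc(OCc2ccccc2)cc(OCc2ccccc2)c1)c1cc(OCc2ccccc2)c(OCc2ccccc2)c([Sn](C)(C)C)c1
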